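**Retrosynthetic overview**
1. The target is cut back to CO2 and a ten-membered 7-ethynyl-6-mesyloxy carbocycle. One operation joins the CO2 carbon to the internal alkyne carbon C11 (C11–C12) and a CO2 oxygen to C6 (carboxylate displaces the mesylate with inversion), which closes the cis-fused α-methylene-γ-lactone last.
2. Enabling feature: on the ring C1–C10 the ethynyl group (C11≡C13) on C7 sits next to the C6–OMs carbon. A carboxylate born on C11 is therefore 5-exo-tet to C6, and O–C12–C11–C7–C6 becomes the butyrolactone ring.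
3. The ten-membered ring is closed at C9–C10 by a Nozaki–Hiyama–Kishi reaction of an open-chain (Z)-α-iodoenoate aldehyde.
4. The open chain comes from C6–C7 allenylboration of a cis-epoxy aldehyde (from neryl acetate, Sharpless epoxidation) with an axially chiral allenylboronate that already carries the C8 angelate (from (E)-pent-2-en-4-yn-1-ol by Sharpless epoxidation, Cu-catalysed anti-SN2′ borylation and Mitsunobu angeloylation).
5. Ring order: oxirane (step 4), ten-membered carbocycle (step 14), γ-lactone (step 15).

Key step: step 15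

Remark: germacrane numbering is used (ring C1–C10, lactone carbons C11–C13, ester carbon C14); the SMILES is read as 4R,5S,6R,7R,8S,9S, i.e. a cis-fused 6,12-lactone, an oxirane with C3 and C6 cis (neryl type) and an in-ring cis C1=C10 bond, and the route is built for this isomer.

Step 1
Reactants: 1 neryl acetate
Product: 2 (2Z)-3-methyl-6-oxohex-2-en-1-yl acetate
Conditions: O3 (1.0 equiv), CH2Cl2–MeOH, −78 °C; then Me2S, −78 → 23 °C
Reagents that add atoms: ozone, [O-][O+]=O
Why: Chemoselective ozonolysis: the remote 6,7-alkene is more electron-rich than the 2,3-alkene deactivated by the allylic acetate, so only the isopropylidene end should be cleaved and the Z-geometry (later the C3/C6 cis relationship on the oxirane) is kept.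

Step 2
Reactants: 2 (2Z)-3-methyl-6-oxohex-2-en-1-yl acetate
Product: 3 methyl (2Z,6Z)-8-acetoxy-2-iodo-6-methylocta-2,6-dienoate
Conditions: Ph3P=CHCO2Me, NIS, K2CO3, CH2Cl2, −20 °C; then 2, −20 → 23 °C
Reagents that add atoms: methyl (triphenylphosphoranylidene)acetate, COC(=O)C=P(c1ccccc1)(c1ccccc1)c1ccccc1; N-iodosuccinimide, O=C1CCC(=O)N1I
Why: Halogenation–Wittig olefination: the ylide is iodinated in the flask and the α-iodo ylide should olefinate the aldehyde with the ester trans to the chain, giving the (Z)-α-iodoenoate that later becomes the in-ring cis C1=C10 bond.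

Step 3
Reactants: 3 methyl (2Z,6Z)-8-acetoxy-2-iodo-6-methylocta-2,6-dienoate
Product: 4 methyl (2Z,6Z)-8-hydroxy-2-iodo-6-methylocta-2,6-dienoate
Conditions: K2CO3 (cat.), MeOH, 0 °C
Reagents that add atoms: none
Why: Base-catalysed methanolysis (transesterification) of the allylic acetate; the methyl ester is degenerate towards methoxide and the iodoenoate should survive the cold, weakly basic medium.

Step 4
Reactants: 4 methyl (2Z,6Z)-8-hydroxy-2-iodo-6-methylocta-2,6-dienoate
Product: 5 methyl (2Z)-5-[(2R,3S)-3-(hydroxymethyl)-2-methyloxiran-2-yl]-2-iodopent-2-enoate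
Conditions: Ti(OiPr)4, L-(+)-diethyl tartrate, t-BuOOH, 4 Å MS, CH2Cl2, −20 °C
Reagents that add atoms: tert-butyl hydroperoxide, CC(C)(C)OO
Why: Sharpless asymmetric epoxidation of the Z-allylic alcohol: L-(+)-tartrate should deliver oxygen to the face that gives C4 R and C5 S, the syn addition to the Z-alkene fixes C3 and C6 cis, and the electron-poor iodoenoate is not touched.

Step 5
Reactants: 5 methyl (2Z)-5-[(2R,3S)-3-(hydroxymethyl)-2-methyloxiran-2-yl]-2-iodopent-2-enoate
Product: 6 methyl (2Z)-5-[(2R,3R)-3-formyl-2-methyloxiran-2-yl]-2-iodopent-2-enoate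
Conditions: Dess–Martin periodinane, NaHCO3, CH2Cl2, 0 → 23 °C
Reagents that add atoms: none
Why: Buffered Dess–Martin oxidation should give the α,β-epoxy aldehyde without opening the oxirane or epimerising C5 (the descriptor change at C5 is only a CIP priority change).

Step 6
Reactants: 7 (2E)-pent-2-en-4-yn-1-ol
Product: 8 [(2S,3S)-3-ethynyloxiran-2-yl]methanol
Conditions: Ti(OiPr)4 (cat.), L-(+)-diisopropyl tartrate, t-BuOOH, 4 Å MS, CH2Cl2, −20 °C
Reagents that add atoms: tert-butyl hydroperoxide, CC(C)(C)OO
Why: Sharpless asymmetric epoxidation of the E-allylic alcohol (the alkyne is inert): L-(+)-tartrate should give the (2S,3S)-trans-epoxide, whose alkyne-bearing carbon (future C7) later defines the allene axis.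

Step 7
Reactants: 8 [(2S,3S)-3-ethynyloxiran-2-yl]methanol
Product: 9 tert-butyl{[(2S,3S)-3-ethynyloxiran-2-yl]methoxy}dimethylsilane
Conditions: TBSCl, imidazole, CH2Cl2, 0 °C
Reagents that add atoms: tert-butyldimethylsilyl chloride, CC(C)(C)[Si](C)(C)Cl
Why: Standard silylation of the primary alcohol (the future C9 oxygen), which is unmasked late as the aldehyde for ring closure.

Step 8
Reactants: 9 tert-butyl{[(2S,3S)-3-ethynyloxiran-2-yl]methoxy}dimethylsilane
Product: 10 (2R,aS)-1-[(tert-butyldimethylsilyl)oxy]-5-(pinacolboryl)penta-3,4-dien-2-ol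
Conditions: B2pin2, CuCl (5 mol %), Xantphos (5 mol %), NaOt-Bu (10 mol %), MeOH (2 equiv), THF, 0 °C
Reagents that add atoms: bis(pinacolato)diboron, CC1(C)OB(OC1(C)C)B1OC(C)(C)C(C)(C)O1
Why: Copper-catalysed borylative SN2′ opening of a propargylic oxirane (known for propargylic carbonates and epoxides): syn borylcupration of the alkyne and anti β-oxygen elimination put boron on C13 anti to the C7–O bond, so the C7 centre becomes the (aS) allene axis while C8 keeps its C–O bond.

Step 9
Reactants: 10 (2R,aS)-1-[(tert-butyldimethylsilyl)oxy]-5-(pinacolboryl)penta-3,4-dien-2-ol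
Product: 11 (2S,aS)-1-[(tert-butyldimethylsilyl)oxy]-5-(pinacolboryl)penta-3,4-dien-2-yl (2Z)-2-methylbut-2-enoate
Conditions: angelic acid, PPh3, DIAD, toluene, 0 → 23 °C
Reagents that add atoms: angelic acid, C/C=C(/C)C(=O)O
Why: Mitsunobu esterification: SN2 inversion at C8 (2R to 2S) should give the C8–O configuration of the target, and the neutral conditions avoid base-induced isomerisation of the angelate to the tiglate; the allene axis is not involved.

Step 10
Reactants: 6 methyl (2Z)-5-[(2R,3R)-3-formyl-2-methyloxiran-2-yl]-2-iodopent-2-enoate; 11 allenylboronate angelate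
Product: 13 homopropargylic alcohol (6S carbinol with 7-ethynyl and 8-angelate; full name in the list), via pinacolboryl ether 12 (not isolated)
Conditions: toluene (1 M), 4 Å MS, 23 → 45 °C; then aq. NaHCO3
Reagents that add atoms: none
Why: Allenylboration (propargylation) through a closed six-membered transition state: syn-SE2′ transfers the allene axis to C7, the pseudo-equatorial aldehyde substituent sets C6–OH anti to the C8 branch (syn to the ethynyl group), and this sense coincides with Felkin–Anh attack anti to the oxirane C5–O bond (matched pair), so the 6S carbinol should result; the vinyl iodide, oxirane and esters are inert to the neutral boron reagent.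

Step 11
Reactants: 13 homopropargylic alcohol
Product: 14 C6 methanesulfonate of 13
Conditions: MsCl, Et3N, CH2Cl2, −20 → 0 °C
Reagents that add atoms: methanesulfonyl chloride, CS(=O)(=O)Cl
Why: Sulfonylation of the only free hydroxyl with retention at C6, which places the leaving group on the face opposite to the future lactone oxygen.

Step 12
Reactants: 14 C6 methanesulfonate
Product: 15 primary alcohol (C9–OH)
Conditions: HF·pyridine, pyridine, THF, 0 °C
Reagents that add atoms: none
Why: Buffered fluoride desilylation of the primary TBS ether; the mildly acidic medium should suppress angeloyl migration from O8 to O9 and spare oxirane, mesylate and iodoenoate.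

Step 13
Reactants: 15 primary alcohol
Product: 16 C9 aldehyde (open-chain iodoenoate aldehyde)
Conditions: Dess–Martin periodinane, NaHCO3, CH2Cl2, 0 °C
Reagents that add atoms: none
Why: Dess–Martin oxidation to the α-acyloxy aldehyde under buffered conditions; the aldehyde is used at once to avoid epimerisation at C8.

Step 14
Reactants: 16 C9 aldehyde
Product: 17 ten-membered carbocycle (7-ethynyl-6-mesyloxy-9-hydroxy; full name in the list)
Conditions: CrCl2 (6 equiv), Kishi-type chiral oxazoline–sulfonamide ligand, Et3N, NiCl2 (5 mol %), THF–MeCN, 2 mM, 23 °C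
Reagents that add atoms: none
Why: Nozaki–Hiyama–Kishi alkenylation closes C9–C10 with retention of the iodoenoate geometry (in-ring cis alkene), the cis-oxirane and the Z-enoate pre-bend the chain for ten-membered ring closure, and the chiral Cr(III)–sulfonamide complex is expected to override the weak Felkin bias of the α-acyloxy aldehyde and give the 9S carbinol (syn to the C8 oxygen).

Step 15
Reactants: 17 ten-membered carbocycle
Product: 20 target germacranolide (cis-fused α-methylene-γ-lactone), via silyl acrylate 18 (not isolated), via caesium acrylate 19 (not isolated)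
Conditions: NiBr2·glyme (10 mol %), 4,4′-di-tert-butyl-2,2′-bipyridine (12 mol %), (EtO)2MeSiH (1.3 equiv), Cs2CO3 (2 equiv), CO2 (1 atm), DMF, 0 → 23 °C; then 45 °C
Reagents that add atoms: carbon dioxide, O=C=O
Why: Proposed new method: a bipyridine-ligated Ni–H (from Ni(II), silane and carbonate) should insert the terminal alkyne of 17 in the Markovnikov sense (H to C13, Ni to the internal carbon C11), the α-alkenylnickel inserts CO2 to make C11–C12, the silane turns the nickel carboxylate over to silyl acrylate 18, carbonate frees caesium acrylate 19, and its carboxylate oxygen displaces the C6 mesylate to make O–C6. The closest known reaction types are Ni–H-catalysed Markovnikov hydroalkylation of terminal alkynes to 1,1-disubstituted alkenes, CO2 insertion into alkenylnickel species in the reductive carboxylation of alkenyl halides and triflates, copper hydride/silane hydrocarboxylation of alkynes, and γ-lactone formation by carboxylate displacement of a sulfonate; their merger on a terminal alkyne is new. The γ-lactone closes 5-exo-tet. The only centre that changes is C6, set by stereospecific SN2 inversion (6S mesylate to 6R C–O), which turns the syn C6–O/ethynyl array of 17 into the cis ring fusion. The step needs Markovnikov regioselectivity, which the known preference of Ni–H/bipyridine for nickel at the substituted carbon and the branched propargylic C7 should secure, and chemoselectivity for the alkyne over the two trisubstituted enoates, which insert Ni–H far more slowly, with the silane kept near one equivalent to spare the product acrylate. Lactonisation at C6 should outrun oxirane opening at C5 (six-membered ring, poorer leaving group) and E2, because the mesylate can sit anti to C11 in a gauche C5–C6–C7–C8 ring conformation.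

**Compound list**
1 | neryl acetate, (2Z)-3,7-dimethylocta-2,6-dien-1-yl acetate | CC(C)=CCC/C(C)=C\COC(C)=O | starting material
2 | (2Z)-3-methyl-6-oxohex-2-en-1-yl acetate | O=CCC/C(C)=C\COC(C)=O | intermediate
3 | methyl (2Z,6Z)-8-acetoxy-2-iodo-6-methylocta-2,6-dienoate | COC(=O)/C(I)=C/CC/C(C)=C\COC(C)=O | intermediate
4 | methyl (2Z,6Z)-8-hydroxy-2-iodo-6-methylocta-2,6-dienoate | COC(=O)/C(I)=C/CC/C(C)=C\CO | intermediate
5 | methyl (2Z)-5-[(2R,3S)-3-(hydroxymethyl)-2-methyloxiran-2-yl]-2-iodopent-2-enoate | COC(=O)/C(I)=C/CC[C@@]1(C)O[C@H]1CO | intermediate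
6 | methyl (2Z)-5-[(2R,3R)-3-formyl-2-methyloxiran-2-yl]-2-iodopent-2-enoate | COC(=O)/C(I)=C/CC[C@@]1(C)O[C@H]1C=O | intermediate
7 | (2E)-pent-2-en-4-yn-1-ol | C#C/C=C/CO | starting material
8 | [(2S,3S)-3-ethynyloxiran-2-yl]methanol | C#C[C@@H]1O[C@H]1CO | intermediate
9 | tert-butyl{[(2S,3S)-3-ethynyloxiran-2-yl]methoxy}dimethylsilane | C#C[C@@H]1O[C@H]1CO[Si](C)(C)C(C)(C)C | intermediate
10 | (2R,aS)-1-[(tert-butyldimethylsilyl)oxy]-5-(4,4,5,5-tetramethyl-1,3,2-dioxaborolan-2-yl)penta-3,4-dien-2-ol | CC1(C)OB(OC1(C)C)C([H])=[C@@]=C([H])[C@@H](O)CO[Si](C)(C)C(C)(C)C | intermediate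
11 | (2S,aS)-1-[(tert-butyldimethylsilyl)oxy]-5-(4,4,5,5-tetramethyl-1,3,2-dioxaborolan-2-yl)penta-3,4-dien-2-yl (2Z)-2-methylbut-2-enoate | CC1(C)OB(OC1(C)C)C([H])=[C@@]=C([H])[C@H](OC(=O)/C(C)=C\C)CO[Si](C)(C)C(C)(C)C | intermediate
12 | O6-pinacolboryl ether of 13 (same configuration as 13) | COC(=O)/C(I)=C/CC[C@@]1(C)O[C@H]1[C@@H](OB2OC(C)(C)C(C)(C)O2)[C@H](C#C)[C@H](OC(=O)/C(C)=C\C)CO[Si](C)(C)C(C)(C)C | intermediate (not isolated)
13 | methyl (2Z)-5-[(2R,3S)-3-{(1S,2S,3S)-4-[(tert-butyldimethylsilyl)oxy]-2-ethynyl-1-hydroxy-3-[(2Z)-2-methylbut-2-enoyloxy]butyl}-2-methyloxiran-2-yl]-2-iodopent-2-enoate | COC(=O)/C(I)=C/CC[C@@]1(C)O[C@H]1[C@@H](O)[C@H](C#C)[C@H](OC(=O)/C(C)=C\C)CO[Si](C)(C)C(C)(C)C | intermediate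
14 | methyl (2Z)-5-[(2R,3S)-3-{(1S,2R,3S)-4-[(tert-butyldimethylsilyl)oxy]-2-ethynyl-1-(methanesulfonyloxy)-3-[(2Z)-2-methylbut-2-enoyloxy]butyl}-2-methyloxiran-2-yl]-2-iodopent-2-enoate | COC(=O)/C(I)=C/CC[C@@]1(C)O[C@H]1[C@@H](OS(C)(=O)=O)[C@H](C#C)[C@H](OC(=O)/C(C)=C\C)CO[Si](C)(C)C(C)(C)C | intermediate
15 | methyl (2Z)-5-[(2R,3S)-3-{(1S,2R,3S)-2-ethynyl-4-hydroxy-1-(methanesulfonyloxy)-3-[(2Z)-2-methylbut-2-enoyloxy]butyl}-2-methyloxiran-2-yl]-2-iodopent-2-enoate | COC(=O)/C(I)=C/CC[C@@]1(C)O[C@H]1[C@@H](OS(C)(=O)=O)[C@H](C#C)[C@H](OC(=O)/C(C)=C\C)CO | intermediate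
16 | methyl (2Z)-5-[(2R,3S)-3-{(1S,2R,3S)-2-ethynyl-1-(methanesulfonyloxy)-3-[(2Z)-2-methylbut-2-enoyloxy]-4-oxobutyl}-2-methyloxiran-2-yl]-2-iodopent-2-enoate | COC(=O)/C(I)=C/CC[C@@]1(C)O[C@H]1[C@@H](OS(C)(=O)=O)[C@H](C#C)[C@H](OC(=O)/C(C)=C\C)C=O | intermediate
17 | ten-membered carbocycle, germacrane numbering: methyl (4R,5S,6S,7R,8S,9S)-8-angeloyloxy-4,5-epoxy-7-ethynyl-9-hydroxy-6-(methanesulfonyloxy)-4-methylcyclodec-1(10)-ene-10-carboxylate, in-ring cis C1=C10 | CS(=O)(=O)O[C@H]2[C@H](C#C)[C@H](OC(=O)/C(C)=C\C)[C@@H](O)/C(C(=O)OC)=C\CC[C@@]1(C)O[C@@H]21 | intermediate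
18 | diethoxy(methyl)silyl ester of the C7 acrylic acid of 17 (C7 bears C(=CH2)CO2Si; ring stereocentres as in 17) | CS(=O)(=O)O[C@H]2[C@H](C(=C)C(=O)O[Si](C)(OCC)OCC)[C@H](OC(=O)/C(C)=C\C)[C@@H](O)/C(C(=O)OC)=C\CC[C@@]1(C)O[C@@H]21 | intermediate (not isolated)
19 | caesium salt of the C7 acrylic acid (ring stereocentres as in 17) | CS(=O)(=O)O[C@H]2[C@H](C(=C)C(=O)[O-])[C@H](OC(=O)/C(C)=C\C)[C@@H](O)/C(C(=O)OC)=C\CC[C@@]1(C)O[C@@H]21.[Cs+] | intermediate (not isolated)
20 | methyl (4R,5S,6R,7R,8S,9S)-8-angeloyloxy-4,5-epoxy-9-hydroxygermacra-1(10),11(13)-dien-12,6-olid-14-oate (cis-fused lactone, in-ring cis C1=C10) | C=C1C(=O)O[C@@H]2[C@H]1[C@H](OC(=O)/C(C)=C\C)[C@@H](O)/C(C(=O)OC)=C\CC[C@@]1(C)O[C@@H]21 | target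

**Step count and risks**
Total steps: 15. Longest linear sequence: 11 (steps 1–5 and 10–15).

Steps most likely to fail:

1. Step 15. The Ni–H may add to the alkyne with the wrong regiochemistry, may be drained by CO2 (formate) or by conjugate reduction of the enoates and of the product, and the acrylate may eliminate the mesylate instead of displacing it. The fallback uses known reactions and sets out from 17. Ruthenium-catalysed Markovnikov hydrosilylation ([Cp*Ru(MeCN)3]PF6, Et3SiH, CH2Cl2, 0 °C) should give the 1-(triethylsilyl)ethenyl compound F1. Iododesilylation (NIS, 2,6-lutidine, HFIP–CH2Cl2, 0 °C) should give the 1-iodoethenyl compound F2. Nickel-catalysed reductive carboxylation of this alkenyl iodide with CO2 (NiCl2(PPh3)2, Mn, DMA, 23 °C), then Cs2CO3 at 40 °C, should lead through the same 5-exo-tet displacement to 20, where the fallback rejoins the route.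

2. Step 14. Facial selectivity at C9 may be poor or substrate-controlled (Felkin addition anti to the C8 acyloxy group would favour the 9-epimer), and oligomerisation competes with the slow ten-membered ring closure. The fallback sets out from 16 and sets C9 by inversion instead of by addition. Ligand-free Ni/Cr cyclisation (CrCl2, NiCl2 cat., DMSO, 2 mM) is taken to the substrate-controlled 9-epi carbinol F3. Mitsunobu reaction with chloroacetic acid (PPh3, DIAD, toluene) should give the inverted (9S)-chloroacetate F4. Selective cleavage with thiourea/NaHCO3 (EtOH, 23 °C) should give 17, where the fallback rejoins the route.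

3. Step 10. Addition of the hindered pinacol allenylboronate may be slow, the cis-epoxy aldehyde may decompose meanwhile, and forcing the temperature may erode the closed transition state. The fallback sets out from 11 and changes the boron donor. Transesterification with methylboronic acid (acetone–0.1 M HCl, 23 °C) should give the free allenylboronic acid F5, which is far more electrophilic at boron and should add to 6 in toluene at −20 °C through the same closed transition state. Aqueous work-up should give 13, where the fallback rejoins the route.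

**Further compounds**
F1 | step 15 | C7 1-(triethylsilyl)ethenyl analogue of 17 | CS(=O)(=O)O[C@H]2[C@H](C(=C)[Si](CC)(CC)CC)[C@H](OC(=O)/C(C)=C\C)[C@@H](O)/C(C(=O)OC)=C\CC[C@@]1(C)O[C@@H]21
F2 | step 15 | C7 1-iodoethenyl analogue of 17 | CS(=O)(=O)O[C@H]2[C@H](C(=C)I)[C@H](OC(=O)/C(C)=C\C)[C@@H](O)/C(C(=O)OC)=C\CC[C@@]1(C)O[C@@H]21
F3 | step 14 | 9-epi-17 (9R carbinol) | CS(=O)(=O)O[C@H]2[C@H](C#C)[C@H](OC(=O)/C(C)=C\C)[C@H](O)/C(C(=O)OC)=C\CC[C@@]1(C)O[C@@H]21
F4 | step 14 | (9S)-chloroacetate of 17 | CS(=O)(=O)O[C@H]2[C@H](C#C)[C@H](OC(=O)/C(C)=C\C)[C@@H](OC(=O)CCl)/C(C(=O)OC)=C\CC[C@@]1(C)O[C@@H]21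
F5 | step 10 | free allenylboronic acid corresponding to 11, (2S,aS) | OB(O)C([H])=[C@@]=C([H])[C@H](OC(=O)/C(C)=C\C)CO[Si](C)(C)C(C)(C)C
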